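At 2.5 h the flask stands later than any reading, so its state has to be carried forward from the runs.

common to all: electrophile 10 mM
- violet: nucleophile 3 equiv; free base 0.60 equiv; run made earlier
- ochre: nucleophile 3 equiv; free base 0.90 equiv; run made earlier
- green: nucleophile 4.5 equiv; free base 1.2 equiv; run made earlier
- flask: nucleophile 3.00 equiv; free base 1.20 equiv; time 2.5 h

- violet (time / min: electrophile / %, target / %): 30.0: 26.2, 8.6; 60.0: 13.3, 12.4; 90.0: 8.3, 12.7; 120: 6.0, 13.3
- ochre (time / min: electrophile / %, target / %): 10.0: 53.4, 5.1; 20.0: 35.5, 7.4; 50.0: 16.1, 10.5; 120: 5.5, 13.6
- green (time / min: electrophile / %, target / %): 30.0: 24.4, 12.8; 60.0: 11.7, 17.0; 90.0: 6.7, 18.4; 120: 3.9, 19.7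

(standard deviation of a reading: 0.3 percentage points)

- the earlier runs do not show how much of nucleophile is bound; that part of a forecast is a guess

- part of the electrophile that has reacted at 2.5 h
- share of the unused nucleophile that is free and not bound as protonated nucleophile, at 2.5 h

1. The violet run has the flask's 3 equiv of nucleophile. Its last reading of electrophile is 6.0%, against 5.5% in the ochre run, which has more free base. Violet serves as the gauge.
2. The zero of the scale is the symmetric case, electrophile meeting electrophile. There the pairing clock, electrophile consumed over electrophile left, grows with charged [electrophile] times time. Scaled from violet, the flask's clock reads 19.6.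
3. The share left is the inverse of one plus the clock, 4.86%, so 95.1% of the electrophile has reacted.
4. Target is taken as a minor channel, pseudo-first-order with nucleophile in excess, growing with the logarithm of one plus the clock. Violet's 13.3% scales to 14.3%.
5. With one acid set free per target, all of it on nucleophile, 95.0% stays free.
6. That last link is weak, since 1.20 equiv of free base is also present. Reforged on the statistical case, the acid set free is taken to spread in proportion to 3.00 equiv of nucleophile and 1.20 equiv of free base, and 96.4% stays free.

The forecast gives 96% and 75%, taking “perhaps more than one acid per electrophile consumed”. On the free share, this reckoning stands higher.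

The flask gives 96.2% reacted and 97.2% free.

    electrophile + nucleophile → acid set free + target (k = 14.0 M⁻¹ h⁻¹)
    nucleophile + acid set free ⇌ protonated nucleophile, settled at all times (K = 780 M⁻¹)
    acid set free + free base ⇌ salt of the base (K = 4.10 × 10⁵ M⁻¹, k = 830 M⁻¹ h⁻¹)
    2 electrophile → homo dimer (k = 230 M⁻¹ h⁻¹)
    electrophile + target → side product (k = 92.0 M⁻¹ h⁻¹)

The forecast's free share lies 22 percentage points below the flask's, where at 2.50 h protonated nucleophile stands at 0.799 mM beside 0.931 mM of salt of the base. A neighbouring flask charged with 4.0 mM of electrophile, at the same equivalents and time, is reckoned at a clock of 7.83. The reckoning then gives 11.3% of electrophile left, 10.3% of target and 97.5% free. That neighbouring flask holds 11.6% of target, a free share of 97.7%, and 13.3% of electrophile.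

The numbers in the tables were generated by integration for substances that don't exist.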